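**Retrosynthetic overview**
1. Last bond: O1–C2 of ring C, by intramolecular Mitsunobu etherification of a phenol/primary alcohol. That diol is the reduction product of a (3S)-3-aryl-3,4-dihydrocoumarin, whose lactone protects the ring A phenol and carries C2.
2. Key disconnection C3–C1′: C3 is used as an enolonium (a2) equivalent, a racemic α-bromo lactone, and C1′ as an arylzinc. Both carbons are natural nucleophiles (lactone α-carbon; ortho carbon of a phenol ether). An enantioconvergent nickel coupling sets C3 as S in the bond-forming event.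
3. The α-bromo lactone comes in one operation from osthole, which supplies ring A, the prenyl group, the 7-oxygen and C2–C4.
4. The arylzinc comes by ortho-lithiation of the MOM ether of 2,2-dimethyl-2H-chromen-5-ol, made from cyclohexane-1,3-dione and prenal.
5. Ring order: dimethylpyran ring, then aromatic ring B (aromatisation); ring A and the lactone are bought with osthole; ring C is closed last, before one-pot removal of both O-protecting groups.

Assumption: the sense of induction of the chiral catalyst in step 5 (and in its fallback) cannot be read from precedent for this substrate class; the Ph-pybox of step 5 is defined as the enantiomer that gives (3S) in a pilot run. In the fallback, the enantiomer written is taken as the one giving (3S), and the mirror-image ligand is used if a pilot run shows (3R).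
Assumption: osthole, a bulk natural product sold at gram-to-kilogram scale, counts as a cheap commercial starting material.

Step 1
Reactants: 1 cyclohexane-1,3-dione; 2 3-methylbut-2-enal (prenal)
Product: 3 2,2-dimethyl-2,6,7,8-tetrahydro-5H-chromen-5-one
Conditions: ethylenediammonium diacetate (10 mol%), MeOH, rt, 6 h
Reagents that add atoms: none
Why: Knoevenagel condensation of the 1,3-dione with the enal followed by oxa-6π-electrocyclisation (formal [3+3] annulation) builds the 2,2-dimethyl-2H-pyran ring in one operation; no stereocentre is formed.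

Step 2
Reactants: 3 2,2-dimethyl-2,6,7,8-tetrahydro-5H-chromen-5-one
Product: 5 2,2-dimethyl-2H-chromen-5-ol, via α-phenylselanyl ketone 4 (not isolated)
Conditions: LiN(i-Pr)2 (1.1 equiv), THF, −78 °C; PhSeCl (1.1 equiv), −78 °C; then pyridine, 30% H2O2, 0 °C → rt
Reagents that add atoms: none
Why: the kinetic α′-enolate of the vinylogous ester is selenenylated at C6, and selenoxide syn-elimination gives a cross-conjugated dienone that tautomerises to the phenol (selenoxide elimination/aromatisation).

Step 3
Reactants: 5 2,2-dimethyl-2H-chromen-5-ol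
Product: 6 5-(methoxymethoxy)-2,2-dimethyl-2H-chromene
Conditions: NaH (1.2 equiv), THF/DMF, 0 °C; MOMCl (1.2 equiv), 0 °C → rt
Reagents that add atoms: chloromethyl methyl ether (MOMCl), COCCl
Why: Williamson-type O-alkylation of the phenoxide installs a MOM ether that is base- and hydride-stable and is the directing group for the later ortho-lithiation.

Step 4
Reactants: 7 osthole [7-methoxy-8-(3-methylbut-2-en-1-yl)-2H-chromen-2-one]
Product: 9 rac-3-bromo-7-methoxy-8-(3-methylbut-2-en-1-yl)chroman-2-one, via silyl ketene acetal 8 (not isolated)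
Conditions: [(Ph3P)CuH]6 (2 mol%), PhMe2SiH (1.15 equiv), toluene, rt; then THF, −78 °C, NBS (1.15 equiv)
Reagents that add atoms: N-bromosuccinimide (NBS), O=C1CCC(=O)N1Br
Why: copper-hydride-catalysed conjugate hydrosilylation (1,4-reduction) touches only the coumarin C3=C4 bond and leaves the silyl ketene acetal, which is brominated at C3 at −78 °C far faster than the prenyl alkene or the arene react (tandem 1,4-reduction/electrophilic α-bromination); the new stereocentre is racemic by design.

Step 5
Reactants: 6 5-(methoxymethoxy)-2,2-dimethyl-2H-chromene (1.5 equiv); 9 rac-3-bromo-7-methoxy-8-(3-methylbut-2-en-1-yl)chroman-2-one (1.0 equiv)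
Product: 12 (3S)-7-methoxy-3-[5-(methoxymethoxy)-2,2-dimethyl-2H-chromen-6-yl]-8-(3-methylbut-2-en-1-yl)chroman-2-one, via aryllithium 10 (not isolated), via arylzinc iodide 11 (not isolated)
Conditions: 6, n-BuLi (1.5 equiv), THF, 0 °C, 1 h; ZnI2 (1.6 equiv), −20 °C → rt; then added to 9, NiCl2·DME (10 mol%), chiral Ph-pybox (13 mol%) of the sense that gives the (3S) product, DME/THF, −30 °C, 12 h; crude 12 used at once
Reagents that add atoms: none
Why: Proposed new method: directed ortho-metalation of 6 (C6 is the only position ortho to OMOM) and Li→Zn exchange give a weakly basic arylzinc; the monovalent aryl–nickel–pybox species abstracts bromine from racemic 9 to give a planar α-lactonyl radical (the C3 enolonium/a2 equivalent, its configuration erased), which is captured by the chiral divalent aryl–nickel complex and reductively eliminates from trivalent nickel with the ligand fixing C3 as S; the closest known reaction type is the nickel/pybox-catalysed stereoconvergent Negishi α-arylation of racemic α-bromo ketones with arylzinc reagents (and related arylations of α-halo esters and amides), the new elements being the aryl-lactone electrophile and the ortho-alkoxy arylzinc, and at −30 °C the zinc reagent should neither eliminate HBr from 9 nor epimerise 12.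

Step 6
Reactants: 12 (3S)-7-methoxy-3-[5-(methoxymethoxy)-2,2-dimethyl-2H-chromen-6-yl]-8-(3-methylbut-2-en-1-yl)chroman-2-one
Product: 13 6-{(2S)-3-hydroxy-2-[5-(methoxymethoxy)-2,2-dimethyl-2H-chromen-6-yl]propyl}-3-methoxy-2-(3-methylbut-2-en-1-yl)phenol
Conditions: LiAlH4 (1.5 equiv), THF, −20 → 0 °C; then H2O
Reagents that add atoms: none
Why: hydride reduction of the activated aryl lactone is much faster than α-deprotonation, so C3 is carried over unchanged and is no longer epimerisable afterwards, while only the ring A phenol is unmasked (ester reduction; MOM ether, prenyl and chromene alkenes are inert).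

Step 7
Reactants: 13 6-{(2S)-3-hydroxy-2-[5-(methoxymethoxy)-2,2-dimethyl-2H-chromen-6-yl]propyl}-3-methoxy-2-(3-methylbut-2-en-1-yl)phenol
Product: 14 (3S)-7-methoxy-3-[5-(methoxymethoxy)-2,2-dimethyl-2H-chromen-6-yl]-8-(3-methylbut-2-en-1-yl)chromane
Conditions: PPh3 (1.5 equiv), DIAD (1.5 equiv), THF (0.02 M), 0 °C → rt
Reagents that add atoms: none
Why: intramolecular Mitsunobu etherification, in which the only free phenol displaces the activated primary alcohol in a 6-exo-tet closure of ring C; C3 is not a reacting centre, so its configuration is untouched.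

Step 8
Reactants: 14 (3S)-7-methoxy-3-[5-(methoxymethoxy)-2,2-dimethyl-2H-chromen-6-yl]-8-(3-methylbut-2-en-1-yl)chromane
Product: 16 (3S)-3-(5-hydroxy-2,2-dimethyl-2H-chromen-6-yl)-8-(3-methylbut-2-en-1-yl)chroman-7-ol, via 7-phenol MOM ether 15 (not isolated)
Conditions: NaSEt (5 equiv), DMF, 120 °C, 3 h; cool to 0 °C, N2 sweep, MeOH, conc. HCl (to about 2 M), 40 °C, 2 h
Reagents that add atoms: none
Why: SN2 O-demethylation by thiolate (aryl methyl ether cleavage) is acid-free and leaves both alkenes alone, and the acid needed for work-up then solvolyses the MOM acetal with methanol trapping the methoxymethyl cation; no stereocentre is involved.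

**Compound list**
1 | cyclohexane-1,3-dione | O=C1CCCC(=O)C1 | starting material
2 | 3-methylbut-2-enal (prenal) | CC(C)=CC=O | starting material
3 | 2,2-dimethyl-2,6,7,8-tetrahydro-5H-chromen-5-one | CC1(C)C=CC2=C(O1)CCCC2=O | intermediate
4 | 2,2-dimethyl-6-(phenylselanyl)-2,6,7,8-tetrahydro-5H-chromen-5-one (racemic) | CC1(C)C=CC2=C(O1)CCC([Se]c1ccccc1)C2=O | intermediate
5 | 2,2-dimethyl-2H-chromen-5-ol | CC1(C)C=Cc2c(O)cccc2O1 | intermediate
6 | 5-(methoxymethoxy)-2,2-dimethyl-2H-chromene | COCOc1cccc2OC(C)(C)C=Cc12 | intermediate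
7 | osthole, 7-methoxy-8-(3-methylbut-2-en-1-yl)-2H-chromen-2-one | CC(C)=CCc1c(OC)ccc2C=CC(=O)Oc12 | starting material
8 | dimethyl{[7-methoxy-8-(3-methylbut-2-en-1-yl)-4H-chromen-2-yl]oxy}phenylsilane | CC(C)=CCc1c(OC)ccc2CC=C(O[Si](C)(C)c3ccccc3)Oc12 | intermediate
9 | rac-3-bromo-7-methoxy-8-(3-methylbut-2-en-1-yl)chroman-2-one | CC(C)=CCc1c(OC)ccc2CC(Br)C(=O)Oc12 | intermediate
10 | [5-(methoxymethoxy)-2,2-dimethyl-2H-chromen-6-yl]lithium | [Li]c1ccc2OC(C)(C)C=Cc2c1OCOC | intermediate
11 | [5-(methoxymethoxy)-2,2-dimethyl-2H-chromen-6-yl]zinc iodide | I[Zn]c1ccc2OC(C)(C)C=Cc2c1OCOC | intermediate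
12 | (3S)-7-methoxy-3-[5-(methoxymethoxy)-2,2-dimethyl-2H-chromen-6-yl]-8-(3-methylbut-2-en-1-yl)chroman-2-one | CC(C)=CCc1c(OC)ccc2c1OC(=O)[C@H](c1ccc3OC(C)(C)C=Cc3c1OCOC)C2 | intermediate
13 | 6-{(2S)-3-hydroxy-2-[5-(methoxymethoxy)-2,2-dimethyl-2H-chromen-6-yl]propyl}-3-methoxy-2-(3-methylbut-2-en-1-yl)phenol | CC(C)=CCc1c(OC)ccc(C[C@H](CO)c2ccc3OC(C)(C)C=Cc3c2OCOC)c1O | intermediate
14 | (3S)-7-methoxy-3-[5-(methoxymethoxy)-2,2-dimethyl-2H-chromen-6-yl]-8-(3-methylbut-2-en-1-yl)chromane | CC(C)=CCc1c(OC)ccc2c1OC[C@H](c1ccc3OC(C)(C)C=Cc3c1OCOC)C2 | intermediate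
15 | (3S)-3-[5-(methoxymethoxy)-2,2-dimethyl-2H-chromen-6-yl]-8-(3-methylbut-2-en-1-yl)chroman-7-ol | CC(C)=CCc1c(O)ccc2c1OC[C@H](c1ccc3OC(C)(C)C=Cc3c1OCOC)C2 | intermediate
16 | (3S)-3-(5-hydroxy-2,2-dimethyl-2H-chromen-6-yl)-8-(3-methylbut-2-en-1-yl)chroman-7-ol | CC(C)=CCc1c(O)ccc2c1OC[C@H](c1ccc3c(c1O)C=CC(C)(C)O3)C2 | target

**Step count and risks**
Total steps: 8. Longest linear sequence: 7 (steps 1, 2, 3, 5, 6, 7, 8); step 4 is the one-step side branch.

The step most likely to fail is step 5. The risks are elimination of HBr from 9 back to osthole, slow transmetalation of the ortho-alkoxy arylzinc, and low ee on a lactone electrophile. The fallback sets out from 9 (with 11) and comes back at 13, moving the stereo-determining event from the coupling to the reduction. Compounds 9 and 11 are coupled with an achiral catalyst (NiCl2·DME, 4,4′-di-tert-butyl-2,2′-bipyridine, THF/DMA, 0 °C) to give racemic 7-methoxy-3-[5-(methoxymethoxy)-2,2-dimethyl-2H-chromen-6-yl]-8-(3-methylbut-2-en-1-yl)chroman-2-one F1. This is reduced with i-Bu2AlH (toluene, −78 °C) to the lactol 7-methoxy-3-[5-(methoxymethoxy)-2,2-dimethyl-2H-chromen-6-yl]-8-(3-methylbut-2-en-1-yl)chroman-2-ol F2, a masked, freely epimerising α-aryl aldehyde. F2 is hydrogenated under dynamic kinetic resolution with RuCl2[(S)-Xyl-SDP][(R,R)-DPEN], KOt-Bu, i-PrOH, H2 (20–50 atm), rt. Base racemises the open hydroxy-aldehyde through its enolate while the chiral ruthenium hydride reduces one enantiomer faster, giving 13; this carbonyl-selective catalyst leaves the C=C bonds alone.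

The second is step 4. Residual silane, phosphine or copper may interfere with NBS, or the lactone may be over-reduced. The fallback sets out from 7 and comes back at 8. The conjugate reduction is run with a proton quench ([(Ph3P)CuH]6 cat., polymethylhydrosiloxane, t-BuOH, toluene, rt) and 7-methoxy-8-(3-methylbut-2-en-1-yl)chroman-2-one (dihydroosthole) F3 is isolated. The ketene acetal is then made by deprotonation instead of reduction: LiN(SiMe3)2 is added to F3 and PhMe2SiCl in THF at −78 °C (in situ quench) to reach 8, which is brominated with NBS as in step 4.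

The third is step 8. In the acid stage the free 7-phenol sits next to the prenyl group (risk of cyclisation to a dimethylchroman), and the electron-rich chromene is exposed to acid in the presence of thiol. The fallback sets out from 14 and comes back at 16, inverting the order with isolation. The MOM group is removed first, while O7 is still methylated and no thiol is present (2 M HCl, MeOH/THF, 40 °C, or pyridinium p-toluenesulfonate, t-BuOH, 80 °C), giving 6-[(3S)-7-methoxy-8-(3-methylbut-2-en-1-yl)chroman-3-yl]-2,2-dimethyl-2H-chromen-5-ol F4. NaSEt (6 equiv) in DMF at 120 °C with a buffered aqueous NH4Cl work-up then gives 16 without acid exposure of the free prenylphenol.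

**Further compounds**
F1 | step 5 | rac-7-methoxy-3-[5-(methoxymethoxy)-2,2-dimethyl-2H-chromen-6-yl]-8-(3-methylbut-2-en-1-yl)chroman-2-one | CC(C)=CCc1c(OC)ccc2c1OC(=O)C(c1ccc3OC(C)(C)C=Cc3c1OCOC)C2
F2 | step 5 | 7-methoxy-3-[5-(methoxymethoxy)-2,2-dimethyl-2H-chromen-6-yl]-8-(3-methylbut-2-en-1-yl)chroman-2-ol (racemic lactol) | CC(C)=CCc1c(OC)ccc2c1OC(O)C(c1ccc3OC(C)(C)C=Cc3c1OCOC)C2
F3 | step 4 | 7-methoxy-8-(3-methylbut-2-en-1-yl)chroman-2-one (dihydroosthole) | CC(C)=CCc1c(OC)ccc2CCC(=O)Oc12
F4 | step 8 | 6-[(3S)-7-methoxy-8-(3-methylbut-2-en-1-yl)chroman-3-yl]-2,2-dimethyl-2H-chromen-5-ol | CC(C)=CCc1c(OC)ccc2c1OC[C@H](c1ccc3OC(C)(C)C=Cc3c1O)C2
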